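**Strategy.** Ring C is closed last by forming the aryl ketone bond C4–C4a in an intramolecular Friedel–Crafts acylation of the open-chain (S)-3-aryloxy-3-arylpropanoic acid 13. The step exploits the local symmetry of ring A: ether oxygen O1 is para to the geranyl-bearing C6, so the two ring A carbons ortho to O1 (future C4a and C8) are equivalent in the precursor and acylation can only give the 6-geranyl flavanone. The C2 stereocentre is set beforehand by asymmetric transfer hydrogenation and inverted in a Mitsunobu etherification with the symmetric phenol 7, itself made from resorcinol by ortho-lithiation/geranylation and C–H borylation/oxidation.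

Key step: step 9

Remark: the target is the (2S)-flavanone; MOM = methoxymethyl, geranyl = (2E)-3,7-dimethylocta-2,6-dien-1-yl. Resorcinol, geranyl bromide and 3',5'-dihydroxyacetophenone are taken as commercial.

**Route**

Step 1
Reactants: 1 resorcinol
Product: 2 1,3-bis(methoxymethoxy)benzene
Conditions: MOMCl, i-Pr2NEt, CH2Cl2, 0 °C → rt
Reagents that add atoms: chloromethyl methyl ether COCCl
Why: Double O-alkylation of the phenols by the reactive α-chloro ether (Williamson-type acetal formation) should give the bis-MOM ether, which also provides the two directing groups for step 2.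

Step 2
Reactants: 2 1,3-bis(methoxymethoxy)benzene; 3 geranyl bromide
Product: 5 2-geranyl-1,3-bis(methoxymethoxy)benzene, via aryllithium 4 (not isolated)
Conditions: n-BuLi, THF, 0 °C → rt; then CuBr·SMe2 (10 mol %), 3, −78 °C → rt
Reagents that add atoms: n-butyllithium [Li]CCCC (lithium of intermediate 4 only)
Why: Directed ortho-metalation takes the C2–H between the two cooperating OMOM groups, and copper-catalysed SN2 allylation with the primary allylic bromide should give the linear geranyl arene with the E alkene retained.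

Step 3
Reactants: 5 2-geranyl-1,3-bis(methoxymethoxy)benzene
Product: 7 4-geranyl-3,5-bis(methoxymethoxy)phenol, via arylboronate 6 (not isolated)
Conditions: [Ir(OMe)(cod)]2 (1.5 mol %), 4,4'-di-tert-butyl-2,2'-bipyridine (3 mol %), B2pin2, THF, 70 °C; then 30% aq H2O2, 2 M NaOH, 0 °C
Reagents that add atoms: bis(pinacolato)diboron CC1(C)OB(OC1(C)C)B1OC(C)(C)C(C)(C)O1 (boron of intermediate 6 only); hydrogen peroxide OO (phenol oxygen of 7)
Why: Sterically controlled aromatic C–H borylation should take the only ring C–H without an ortho substituent (para to geranyl), and basic peroxide oxidation of the boronate (aryl shift from boron to oxygen) gives the phenol without attacking the unactivated trisubstituted alkenes.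

Step 4
Reactants: 8 3',5'-dihydroxyacetophenone
Product: 9 1-[3,5-bis(methoxymethoxy)phenyl]ethan-1-one
Conditions: MOMCl, i-Pr2NEt, CH2Cl2, 0 °C → rt
Reagents that add atoms: chloromethyl methyl ether COCCl
Why: Williamson-type MOM protection of both phenols, as in step 1, gives a base-stable ketone for the condensation that follows.

Step 5
Reactants: 9 1-[3,5-bis(methoxymethoxy)phenyl]ethan-1-one
Product: 10 methyl 3-[3,5-bis(methoxymethoxy)phenyl]-3-oxopropanoate
Conditions: NaH, (MeO)2CO, THF, reflux; then 1 M HCl to pH 5, 0 °C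
Reagents that add atoms: dimethyl carbonate COC(=O)OC
Why: Crossed Claisen condensation (C-methoxycarbonylation) of the methyl ketone with dimethyl carbonate is made irreversible by the excess of NaH and is a standard entry to aroylacetates.

Step 6
Reactants: 10 methyl 3-[3,5-bis(methoxymethoxy)phenyl]-3-oxopropanoate
Product: 11 methyl (3R)-3-[3,5-bis(methoxymethoxy)phenyl]-3-hydroxypropanoate
Conditions: RuCl[(R,R)-TsDPEN](p-cymene) (1 mol %), HCO2H/Et3N (5:2), DMF, 40 °C
Reagents that add atoms: none
Why: Noyori asymmetric transfer hydrogenation of the aryl ketone through the outer-sphere Ru–H/N–H transition state should, with the (R,R) ligand, give the (R)-carbinol as it does for simple aryl ketones, which sets the future C2 in the configuration opposite to the target.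

Step 7
Reactants: 7 4-geranyl-3,5-bis(methoxymethoxy)phenol; 11 methyl (3R)-3-[3,5-bis(methoxymethoxy)phenyl]-3-hydroxypropanoate
Product: 12 methyl (3S)-3-[3,5-bis(methoxymethoxy)phenyl]-3-[4-geranyl-3,5-bis(methoxymethoxy)phenoxy]propanoate
Conditions: PPh3, DIAD, toluene, 0 °C → rt
Reagents that add atoms: none
Why: Mitsunobu etherification, in which the unhindered phenol displaces the oxyphosphonium-activated benzylic alcohol by SN2 with inversion, should convert the (R)-carbinol into the (S)-aryl ether (C2 of the target), the meta-oxygenated aryl group giving no cation stabilisation that would erode stereospecificity.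

Step 8
Reactants: 12 methyl (3S)-3-[3,5-bis(methoxymethoxy)phenyl]-3-[4-geranyl-3,5-bis(methoxymethoxy)phenoxy]propanoate
Product: 13 (3S)-3-[3,5-bis(methoxymethoxy)phenyl]-3-[4-geranyl-3,5-bis(methoxymethoxy)phenoxy]propanoic acid
Conditions: LiOH·H2O, THF/MeOH/H2O, 0 °C → rt; then 0.5 M HCl to pH 4, 0 °C
Reagents that add atoms: lithium hydroxide [Li+].[OH-] (hydroxyl oxygen of the acid)
Why: Saponification of the methyl ester by acyl attack of hydroxide should be faster at low temperature than α-deprotonation, so the β-aryloxy group is not eliminated, and MOM ethers and alkenes are inert to base.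

Step 9
Reactants: 13 (3S)-3-[3,5-bis(methoxymethoxy)phenyl]-3-[4-geranyl-3,5-bis(methoxymethoxy)phenoxy]propanoic acid
Product: 16 (2S)-2-[3,5-bis(methoxymethoxy)phenyl]-6-geranyl-5,7-bis(methoxymethoxy)-2,3-dihydro-4H-chromen-4-one, via acid chloride 14 (not isolated), via acyl triflate 15 (not isolated)
Conditions: 1-chloro-N,N,2-trimethylprop-1-en-1-amine, CH2Cl2, 0 °C; then 2,6-di-tert-butyl-4-methylpyridine, AgOTf, CH2Cl2, −78 → −20 °C
Reagents that add atoms: 1-chloro-N,N,2-trimethylprop-1-en-1-amine CC(C)=C(Cl)N(C)C (chlorine of intermediate 14 only); silver triflate [Ag+].[O-]S(=O)(=O)C(F)(F)F (triflate of intermediate 15 only)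
Why: The α-chloroenamine turns the acid into acid chloride 14 under neutral conditions, AgOTf exchanges chloride for triflate to give the acylium-like mixed anhydride 15, and the ring A carbon ortho to O1 attacks it, the hindered pyridine taking the proton of the Wheland intermediate so that no free acid meets the geranyl alkenes or the MOM acetals. The closest known reaction type is the intramolecular Friedel–Crafts acylation of 3-aryloxypropanoic acids to chroman-4-ones, here run through an acyl triflate as in Effenberger-type acylations. Ring C closes as a six-membered ring by 6-exo attack of C4a on the acyl carbon C4 (ortho SEAr annulation, C=O exocyclic). No stereocentre is formed; C2 keeps its (S) configuration because no bond to it is broken and the buffered, cold medium should suppress ionisation of the benzylic ether and retro-oxa-Michael opening. The step needs regioselectivity for the 6-geranyl over the 8-geranyl flavanone, which the substrate secures by symmetry since both carbons ortho to O1 are equivalent, and chemoselectivity for ring A over the alkoxylated ring B (indanone closure), which is secured by three oxygen donors (two ortho, one para) activating the ring A carbon against two for ring B and by a six-membered against a five-membered transition state.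

Step 10
Reactants: 16 (2S)-2-[3,5-bis(methoxymethoxy)phenyl]-6-geranyl-5,7-bis(methoxymethoxy)-2,3-dihydro-4H-chromen-4-one
Product: 17 Schizolaenone C
Conditions: 3 M aq HCl, MeOH, 50 °C
Reagents that add atoms: none
Why: Acid-catalysed acetal solvolysis in methanol removes all four MOM groups as dimethoxymethane under conditions commonly used for prenylated and geranylated flavanones, and C2 is not involved so its (S) configuration should persist.

**Compound list**

1 | resorcinol | Oc1cccc(O)c1 | starting material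
2 | 1,3-bis(methoxymethoxy)benzene | COCOc1cccc(OCOC)c1 | intermediate
3 | geranyl bromide, (2E)-1-bromo-3,7-dimethylocta-2,6-diene | CC(C)=CCC/C(C)=C/CBr | starting material
4 | [2,6-bis(methoxymethoxy)phenyl]lithium | COCOc1cccc(OCOC)c1[Li] | intermediate (not isolated)
5 | 2-[(2E)-3,7-dimethylocta-2,6-dien-1-yl]-1,3-bis(methoxymethoxy)benzene | COCOc1cccc(OCOC)c1C/C=C(\C)CCC=C(C)C | intermediate
6 | 2-{4-[(2E)-3,7-dimethylocta-2,6-dien-1-yl]-3,5-bis(methoxymethoxy)phenyl}-4,4,5,5-tetramethyl-1,3,2-dioxaborolane | COCOc1cc(B2OC(C)(C)C(C)(C)O2)cc(OCOC)c1C/C=C(\C)CCC=C(C)C | intermediate (not isolated)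
7 | 4-[(2E)-3,7-dimethylocta-2,6-dien-1-yl]-3,5-bis(methoxymethoxy)phenol | COCOc1cc(O)cc(OCOC)c1C/C=C(\C)CCC=C(C)C | intermediate
8 | 3',5'-dihydroxyacetophenone | CC(=O)c1cc(O)cc(O)c1 | starting material
9 | 1-[3,5-bis(methoxymethoxy)phenyl]ethan-1-one | CC(=O)c1cc(OCOC)cc(OCOC)c1 | intermediate
10 | methyl 3-[3,5-bis(methoxymethoxy)phenyl]-3-oxopropanoate | COC(=O)CC(=O)c1cc(OCOC)cc(OCOC)c1 | intermediate
11 | methyl (3R)-3-[3,5-bis(methoxymethoxy)phenyl]-3-hydroxypropanoate | COC(=O)C[C@H](c1cc(OCOC)cc(OCOC)c1)O | intermediate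
12 | methyl (3S)-3-[3,5-bis(methoxymethoxy)phenyl]-3-{4-[(2E)-3,7-dimethylocta-2,6-dien-1-yl]-3,5-bis(methoxymethoxy)phenoxy}propanoate | COC(=O)C[C@@H](c1cc(OCOC)cc(OCOC)c1)Oc1cc(OCOC)c(C/C=C(\C)CCC=C(C)C)c(OCOC)c1 | intermediate
13 | (3S)-3-[3,5-bis(methoxymethoxy)phenyl]-3-{4-[(2E)-3,7-dimethylocta-2,6-dien-1-yl]-3,5-bis(methoxymethoxy)phenoxy}propanoic acid | OC(=O)C[C@@H](c1cc(OCOC)cc(OCOC)c1)Oc1cc(OCOC)c(C/C=C(\C)CCC=C(C)C)c(OCOC)c1 | intermediate
14 | (3S)-3-[3,5-bis(methoxymethoxy)phenyl]-3-{4-[(2E)-3,7-dimethylocta-2,6-dien-1-yl]-3,5-bis(methoxymethoxy)phenoxy}propanoyl chloride | ClC(=O)C[C@@H](c1cc(OCOC)cc(OCOC)c1)Oc1cc(OCOC)c(C/C=C(\C)CCC=C(C)C)c(OCOC)c1 | intermediate (not isolated)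
15 | mixed anhydride of acid 13 and trifluoromethanesulfonic acid (acyl triflate) | O=C(OS(=O)(=O)C(F)(F)F)C[C@@H](c1cc(OCOC)cc(OCOC)c1)Oc1cc(OCOC)c(C/C=C(\C)CCC=C(C)C)c(OCOC)c1 | intermediate (not isolated)
16 | (2S)-2-[3,5-bis(methoxymethoxy)phenyl]-6-[(2E)-3,7-dimethylocta-2,6-dien-1-yl]-5,7-bis(methoxymethoxy)-2,3-dihydro-4H-chromen-4-one | CC(C)=CCC/C(C)=C/Cc1c(OCOC)cc2c(c1OCOC)C(=O)C[C@@H](c1cc(OCOC)cc(OCOC)c1)O2 | intermediate
17 | Schizolaenone C, (2S)-2-(3,5-dihydroxyphenyl)-6-[(2E)-3,7-dimethylocta-2,6-dien-1-yl]-5,7-dihydroxy-2,3-dihydro-4H-chromen-4-one | CC(C)=CCC/C(C)=C/Cc1c(O)cc2c(c1O)C(=O)C[C@@H](c1cc(O)cc(O)c1)O2 | target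

**Count**

Total steps: 10. Longest linear sequence: 7 steps (1, 2, 3, 7, 8, 9, 10 from resorcinol; equally 4, 5, 6, 7, 8, 9, 10 from 3',5'-dihydroxyacetophenone).

**Steps most likely to fail**

1. Step 9 (key step). The acylating species may attack the alkoxylated ring B instead (five-membered closure). Traces of acid may start cationic cyclisation of the geranyl chain or strip MOM groups. Ionisation of the benzylic ether or retro-oxa-Michael opening may erode the configuration at C2. Fallback (anionic instead of cationic closure of the same bond), setting out from 7 and 11 and returning at 16: phenol 7 would be mono-iodinated ortho to the hydroxyl (I2, morpholine, CH2Cl2, 0 °C; the two ortho positions are equivalent) to give 4-geranyl-2-iodo-3,5-bis(methoxymethoxy)phenol F1. Hydroxy ester 11 would be converted with MeNH(OMe)·HCl and i-PrMgCl (THF, −20 °C) into the (R)-hydroxy Weinreb amide F2. Mitsunobu coupling of F1 with F2 (PPh3, DIAD, toluene) would give the (S)-configured iodoaryl ether Weinreb amide F3. Treatment with t-BuLi (2.1 equiv, THF, −78 °C) would effect iodine–lithium exchange to the aryllithium F4, which attacks the Weinreb amide carbonyl intramolecularly (Parham cyclisation) and releases 16 on aqueous work-up.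

2. Step 7. Dehydration of the activated β-hydroxy ester to the cinnamate may outrun substitution, and partial ionisation at the benzylic carbon may lower the fidelity of inversion. Fallback (remove the acidifying carbonyl during etherification), setting out from 11 and returning at 13: 11 would be reduced with LiBH4 (THF, 0 °C) to the (R)-1-aryl-propane-1,3-diol F5. The primary hydroxyl would be silylated (TBSCl, imidazole, CH2Cl2, 0 °C) to the mono-TBS ether F6. Mitsunobu coupling with phenol 7 would give the (S)-aryl ether F7, and TBAF (THF, 0 °C) would free the primary alcohol F8. Oxidation with TEMPO (cat.) and PhI(OAc)2 in MeCN/pH 7 buffer would pass through the aldehyde F9 and give acid 13.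

3. Step 10. The phenols freed at C5 and C7 may add to the 2',3'-alkene of the geranyl chain under acid (chroman formation), the diene may undergo cationic cyclisation, and prolonged acid may open ring C and racemise C2. Fallback (non-protic exchange of the acetals for silyl ethers, then fluoride), setting out from 16 and returning at 17: TESOTf with 2,2'-bipyridyl (CH2Cl2, 0 °C) would convert the four aromatic MOM ethers into the tetrakis(triethylsilyl) ether F10, and Et3N·3HF (THF, 0 °C) would then release 17.

**Further compounds**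

F1 | step 9 | 4-[(2E)-3,7-dimethylocta-2,6-dien-1-yl]-2-iodo-3,5-bis(methoxymethoxy)phenol | COCOc1cc(O)c(I)c(OCOC)c1C/C=C(\C)CCC=C(C)C
F2 | step 9 | (3R)-3-[3,5-bis(methoxymethoxy)phenyl]-3-hydroxy-N-methoxy-N-methylpropanamide | CON(C)C(=O)C[C@H](c1cc(OCOC)cc(OCOC)c1)O
F3 | step 9 | (3S)-3-[3,5-bis(methoxymethoxy)phenyl]-3-{4-[(2E)-3,7-dimethylocta-2,6-dien-1-yl]-2-iodo-3,5-bis(methoxymethoxy)phenoxy}-N-methoxy-N-methylpropanamide | CON(C)C(=O)C[C@@H](c1cc(OCOC)cc(OCOC)c1)Oc1cc(OCOC)c(C/C=C(\C)CCC=C(C)C)c(OCOC)c1I
F4 | step 9 | aryllithium from F3 (lithium in place of iodine) | CON(C)C(=O)C[C@@H](c1cc(OCOC)cc(OCOC)c1)Oc1cc(OCOC)c(C/C=C(\C)CCC=C(C)C)c(OCOC)c1[Li]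
F5 | step 7 | (1R)-1-[3,5-bis(methoxymethoxy)phenyl]propane-1,3-diol | OCC[C@H](c1cc(OCOC)cc(OCOC)c1)O
F6 | step 7 | (1R)-1-[3,5-bis(methoxymethoxy)phenyl]-3-[(tert-butyldimethylsilyl)oxy]propan-1-ol | CC(C)(C)[Si](C)(C)OCC[C@H](c1cc(OCOC)cc(OCOC)c1)O
F7 | step 7 | tert-butyldimethylsilyl ether of (3S)-3-[3,5-bis(methoxymethoxy)phenyl]-3-{4-[(2E)-3,7-dimethylocta-2,6-dien-1-yl]-3,5-bis(methoxymethoxy)phenoxy}propan-1-ol | CC(C)(C)[Si](C)(C)OCC[C@@H](c1cc(OCOC)cc(OCOC)c1)Oc1cc(OCOC)c(C/C=C(\C)CCC=C(C)C)c(OCOC)c1
F8 | step 7 | (3S)-3-[3,5-bis(methoxymethoxy)phenyl]-3-{4-[(2E)-3,7-dimethylocta-2,6-dien-1-yl]-3,5-bis(methoxymethoxy)phenoxy}propan-1-ol | OCC[C@@H](c1cc(OCOC)cc(OCOC)c1)Oc1cc(OCOC)c(C/C=C(\C)CCC=C(C)C)c(OCOC)c1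
F9 | step 7 | (3S)-3-[3,5-bis(methoxymethoxy)phenyl]-3-{4-[(2E)-3,7-dimethylocta-2,6-dien-1-yl]-3,5-bis(methoxymethoxy)phenoxy}propanal | O=CC[C@@H](c1cc(OCOC)cc(OCOC)c1)Oc1cc(OCOC)c(C/C=C(\C)CCC=C(C)C)c(OCOC)c1
F10 | step 10 | (2S)-2-[3,5-bis(triethylsilyloxy)phenyl]-6-[(2E)-3,7-dimethylocta-2,6-dien-1-yl]-5,7-bis(triethylsilyloxy)-2,3-dihydro-4H-chromen-4-one | CC(C)=CCC/C(C)=C/Cc1c(O[Si](CC)(CC)CC)cc2c(c1O[Si](CC)(CC)CC)C(=O)C[C@@H](c1cc(O[Si](CC)(CC)CC)cc(O[Si](CC)(CC)CC)c1)O2
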